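**Retrosynthetic overview**
1. Target ⇐ mild hydrolysis of a dioxolane that masks the C1 ketone, so the enone is unveiled last.
2. trans-Diol ketal ⇐ hydroxyl-directed 1,2-reduction of an α′-hydroxy enone (C4 carbinol set trans to the C5 hydroxyl by internal hydride delivery).
3. α′-Hydroxy enone ⇐ enantioselective, metal-free phase-transfer aerobic α′-hydroxylation of the racemic α′-alkyl enone (sets the quaternary carbinol C5; proposed new step).
4. α′-Alkyl enone ⇐ α′-alkylation of 1,4-dioxaspiro[4.5]dec-6-en-8-one with a C19 bromide, itself from copper-catalysed coupling of (E)-hex-3-enylmagnesium bromide with 1,13-dibromotridecane.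
5. Ring order: the single six-membered ring is bought intact; no ring is formed.

Assumption: 1,13-dibromotridecane and 1,4-dioxaspiro[4.5]dec-6-en-8-one are taken as catalogue compounds.

**Route**

Step 1
Reactants: 1 (E)-hex-3-en-1-ol
Product: 2 (E)-1-bromohex-3-ene
Conditions: CBr4 (1.1 equiv), PPh3 (1.15 equiv), CH2Cl2, 0 → 23 °C
Reagents that add atoms: carbon tetrabromide, BrC(Br)(Br)Br
Why: Appel reaction of a primary homoallylic alcohol proceeds by SN2 displacement of the oxyphosphonium group and does not touch the (E)-alkene.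

Step 2
Reactants: 2 (E)-1-bromohex-3-ene; 3 1,13-dibromotridecane
Product: 5 (3E)-19-bromononadec-3-ene, via (E)-hex-3-enylmagnesium bromide 4 (not isolated)
Conditions: Mg, THF, 23–40 °C; then added to 3 (3 equiv), Li2CuCl4 (3 mol %), THF, −10 → 23 °C
Reagents that add atoms: none
Why: Kochi-type copper-catalysed sp3–sp3 Grignard cross-coupling, in which the excess dibromide (recovered by distillation) enforces mono-substitution and the alkene geometry is carried over unchanged.

Step 3
Reactants: 6 1,4-dioxaspiro[4.5]dec-6-en-8-one; 5 (3E)-19-bromononadec-3-ene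
Product: 8 rac-9-[(16E)-nonadec-16-en-1-yl]-1,4-dioxaspiro[4.5]dec-6-en-8-one, via lithium dienolate 7 (not isolated)
Conditions: 6 (1.5 equiv), LiN(i-Pr)2 (1.45 equiv), THF, −78 °C; then 5 (1.0 equiv), DMPU, n-Bu4NI (0.2 equiv), −78 → 23 °C
Reagents that add atoms: none
Why: Kinetic α′-deprotonation gives only the cross-conjugated dienolate (the γ-carbon is the ketal carbon and has no hydrogen), which undergoes iodide-assisted SN2 enolate alkylation with the primary bromide; the C9–H centre formed is racemic and is erased in step 4.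

Step 4
Reactants: 8 rac-9-[(16E)-nonadec-16-en-1-yl]-1,4-dioxaspiro[4.5]dec-6-en-8-one
Product: 11 (9S)-9-hydroxy-9-[(16E)-nonadec-16-en-1-yl]-1,4-dioxaspiro[4.5]dec-6-en-8-one, via potassium dienolate 9 (not isolated), via (9S)-9-hydroperoxide 10 (not isolated)
Conditions: O2 (1 atm), N-(9-anthracenylmethyl)-O-allylcinchonidinium or -cinchoninium bromide (10 mol %; a single salt, of the sense that gives (S)-11), P(OEt)3 (2 equiv), 50% aq. KOH, toluene, −20 → 0 °C
Reagents that add atoms: dioxygen, O=O
Why: Proposed new method: enantioconvergent aerobic α′-hydroxylation of a cross-conjugated cyclohexenone dienolate under chiral phase-transfer catalysis — C9–H is the only acidic hydrogen of 8, so interfacial KOH gives one planar dienolate 9, which enters toluene as a tight ion pair with the cinchona-ammonium cation whose anthracenylmethyl arm shields one enolate face; O2 adds at C9 (the only carbon carrying enolate spin density) on the open face to give hydroperoxide 10, which P(OEt)3 reduces with retention before it can close onto the enone, setting the (S) quaternary carbinol; the closest known reaction is the cinchona-ammonium-catalysed O2/P(OEt)3 α-hydroxylation of 2-alkyl-1-tetralones and 2-alkyl-1-indanones, of which 9 is a shape analogue (vinyl plus spiro-dioxolane in place of the benzo ring), and the pseudoenantiomeric salt that leads to the (S) product is assigned by a test reaction.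

Step 5
Reactants: 11 (9S)-9-hydroxy-9-[(16E)-nonadec-16-en-1-yl]-1,4-dioxaspiro[4.5]dec-6-en-8-one
Product: 13 (8S,9S)-9-[(16E)-nonadec-16-en-1-yl]-1,4-dioxaspiro[4.5]dec-6-ene-8,9-diol, via alkoxydiacetoxyborohydride 12 (not isolated)
Conditions: Me4NBH(OAc)3 (5 equiv), MeCN/AcOH (1:1), −30 → 0 °C; aq. NaHCO3 work-up
Reagents that add atoms: none
Why: Evans–Saksena-type hydroxyl-directed reduction in which the tertiary C9 hydroxyl binds boron and delivers hydride to the C8 carbonyl from its own face, so the new C8 hydroxyl is trans to the C9 hydroxyl (8S), while the reagent is too mild to reduce the enone conjugately or to affect the ketal or the chain alkene.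

Step 6
Reactants: 13 (8S,9S)-9-[(16E)-nonadec-16-en-1-yl]-1,4-dioxaspiro[4.5]dec-6-ene-8,9-diol
Product: 14 (4S,5S)-4,5-dihydroxy-5-[(16E)-nonadec-16-en-1-yl]cyclohex-2-en-1-one
Conditions: 0.5 M aq. HCl, THF, 0 → 23 °C, monitored by TLC; NaHCO3 quench
Reagents that add atoms: water, O
Why: Acid-catalysed ketal hydrolysis through an allyl-stabilised oxocarbenium ion is fast for this allylic dioxolane, so dilute cold acid unmasks the enone, as for the ethylene ketal of 4-hydroxycyclohex-2-enone, without dehydrating the tertiary β-hydroxy ketone and without touching either stereocentre.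

**Compound list**
1 | (E)-hex-3-en-1-ol | CC/C=C/CCO | starting material
2 | (E)-1-bromohex-3-ene | CC/C=C/CCBr | intermediate
3 | 1,13-dibromotridecane | BrCCCCCCCCCCCCCBr | starting material
4 | (E)-hex-3-enylmagnesium bromide | CC/C=C/CC[Mg]Br | intermediate (not isolated)
5 | (3E)-19-bromononadec-3-ene [(16E)-1-bromononadec-16-ene] | CC/C=C/CCCCCCCCCCCCCCCBr | intermediate
6 | 1,4-dioxaspiro[4.5]dec-6-en-8-one | O=C1C=CC2(CC1)OCCO2 | starting material
7 | lithium 1,4-dioxaspiro[4.5]deca-6,8-dien-8-olate | [Li+].[O-]C1=CCC2(OCCO2)C=C1 | intermediate (not isolated)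
8 | rac-9-[(16E)-nonadec-16-en-1-yl]-1,4-dioxaspiro[4.5]dec-6-en-8-one (C9 racemic) | CC/C=C/CCCCCCCCCCCCCCCC1CC2(OCCO2)C=CC1=O | intermediate
9 | potassium 9-[(16E)-nonadec-16-en-1-yl]-1,4-dioxaspiro[4.5]deca-6,8-dien-8-olate (carried into toluene as its ion pair with the catalyst cation) | [K+].[O-]C1=C(CCCCCCCCCCCCCCC/C=C/CC)CC2(OCCO2)C=C1 | intermediate (not isolated)
10 | (9S)-9-hydroperoxy-9-[(16E)-nonadec-16-en-1-yl]-1,4-dioxaspiro[4.5]dec-6-en-8-one | CC/C=C/CCCCCCCCCCCCCCC[C@]1(OO)CC2(OCCO2)C=CC1=O | intermediate (not isolated)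
11 | (9S)-9-hydroxy-9-[(16E)-nonadec-16-en-1-yl]-1,4-dioxaspiro[4.5]dec-6-en-8-one | CC/C=C/CCCCCCCCCCCCCCC[C@]1(O)CC2(OCCO2)C=CC1=O | intermediate
12 | tetramethylammonium diacetoxy(hydrido){[(9S)-9-[(16E)-nonadec-16-en-1-yl]-8-oxo-1,4-dioxaspiro[4.5]dec-6-en-9-yl]oxy}borate | C[N+](C)(C)C.CC/C=C/CCCCCCCCCCCCCCC[C@]1(O[BH-](OC(C)=O)OC(C)=O)CC2(OCCO2)C=CC1=O | intermediate (not isolated)
13 | (8S,9S)-9-[(16E)-nonadec-16-en-1-yl]-1,4-dioxaspiro[4.5]dec-6-ene-8,9-diol | CC/C=C/CCCCCCCCCCCCCCC[C@]1(O)CC2(OCCO2)C=C[C@@H]1O | intermediate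
14 | (4S,5S)-4,5-dihydroxy-5-[(16E)-nonadec-16-en-1-yl]cyclohex-2-en-1-one | CC/C=C/CCCCCCCCCCCCCCC[C@]1(O)CC(=O)C=C[C@@H]1O | target

**Step count**
Total steps: 6. Longest linear sequence: 6 (1 → 2 → 5 → 8 → 11 → 13 → 14).

**Three steps most likely to fail**

Step 3 (enolate alkylation with an unactivated C19 bromide). The SN2 step is slow, so proton transfer and polyalkylation can erode the yield. The fallback is the Corey–Enders azaenolate route, setting out from 6 and 5. Compound 6 is condensed with 1,1-dimethylhydrazine (cat. AcOH, EtOH, 50 °C) to 1,1-dimethyl-2-(1,4-dioxaspiro[4.5]dec-6-en-8-ylidene)hydrazine F1. Deprotonation at C9 with LiN(i-Pr)2 (THF, −78 → 0 °C) gives the lithium azaenolate F2, which is far more nucleophilic than 7 and is alkylated by 5 at 0 °C to the 9-alkyl dimethylhydrazone F3. Neutral hydrolysis with aqueous CuCl2 (THF, pH 7 phosphate buffer, 23 °C) leaves the dioxolane intact and returns to the route at 8.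

Step 4 (proposed new hydroxylation). The risks are a low stationary concentration of the weakly acidic dienolate, modest enantioselectivity for a non-benzo-fused enolate, and intramolecular peroxy-Michael closure or C–C cleavage of hydroperoxide 10 if phosphite reduction lags. The fallback is known reagent-controlled enolate oxidation, setting out from 8. NaN(SiMe3)2 (THF, −78 °C) gives the sodium 9-alkyl dienolate F4, which is oxidised at −78 °C with an enantiopure (camphorsulfonyl)oxaziridine, an established method for tetrasubstituted ketone enolates. The antipode that gives the (S) product is chosen by a small screen of the two commercial antipodes. This returns to the route at 11, and the enantiomeric purity can be raised by recrystallising 11 or 13.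

Step 5 (trans-selective reduction). Ligand exchange of the hindered tertiary hydroxyl onto boron may be slow, and a competing external hydride pathway would erode the trans selectivity. The fallback sets out from 11 and accepts a mixture. Reduction with external hydride (NaBH4, CeCl3·7H2O, MeOH, −78 °C) gives 13 together with its C8 epimer, and the two are separated. The epimer, (8R,9S)-9-[(16E)-nonadec-16-en-1-yl]-1,4-dioxaspiro[4.5]dec-6-ene-8,9-diol F5, is inverted at the secondary carbinol by Mitsunobu esterification (4-nitrobenzoic acid, PPh3, DIAD, THF, 0 °C; the tertiary hydroxyl does not react). This gives the (8S,9S)-8-(4-nitrobenzoate) F6, and methanolysis (K2CO3, MeOH, 0 °C) returns to the route at 13.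

**Further compounds**
F1 | step 3 | 1,1-dimethyl-2-(1,4-dioxaspiro[4.5]dec-6-en-8-ylidene)hydrazine (C=N isomer mixture) | CN(C)N=C1C=CC2(CC1)OCCO2
F2 | step 3 | lithium azaenolate of F1 (lithium (1,4-dioxaspiro[4.5]deca-6,8-dien-8-yl)(dimethylamino)azanide) | [Li+].CN(C)[N-]C1=CCC2(OCCO2)C=C1
F3 | step 3 | rac-1,1-dimethyl-2-{9-[(16E)-nonadec-16-en-1-yl]-1,4-dioxaspiro[4.5]dec-6-en-8-ylidene}hydrazine | CC/C=C/CCCCCCCCCCCCCCCC1CC2(OCCO2)C=CC1=NN(C)C
F4 | step 4 | sodium 9-[(16E)-nonadec-16-en-1-yl]-1,4-dioxaspiro[4.5]deca-6,8-dien-8-olate | [Na+].[O-]C1=C(CCCCCCCCCCCCCCC/C=C/CC)CC2(OCCO2)C=C1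
F5 | step 5 | (8R,9S)-9-[(16E)-nonadec-16-en-1-yl]-1,4-dioxaspiro[4.5]dec-6-ene-8,9-diol | CC/C=C/CCCCCCCCCCCCCCC[C@]1(O)CC2(OCCO2)C=C[C@H]1O
F6 | step 5 | (8S,9S)-9-hydroxy-9-[(16E)-nonadec-16-en-1-yl]-1,4-dioxaspiro[4.5]dec-6-en-8-yl 4-nitrobenzoate | CC/C=C/CCCCCCCCCCCCCCC[C@]1(O)CC2(OCCO2)C=C[C@@H]1OC(=O)c1ccc(cc1)[N+](=O)[O-]
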